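## Analysis of the target

The target is an open-chain compound. A thirteen-carbon chain, numbered here C1 (benzylic) to C13, carries one benzene ring (ring A, C1' to C6', with C1' bonded to C1). Ring A is a 5-alkylresorcinol with free hydroxyls on C3' and C5'. The chain bears an acetoxy group on C2, a ketone at C8 and a plain pentyl tail C9–C13.

C2 is the only stereocentre and is R. With no second centre to relate it to, its absolute configuration has to come from a chiral starting material or an enantioselective step.

The sensitive points are three. The secondary acetate must end up as the only acyl group in a molecule with two phenols. The electron-rich resorcinol is easily oxidised. The ketone must be masked whenever carbanions or hydrazine derivatives are present.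

The skeleton is simple. The difficulty lies in telling three hydroxyls apart and in setting C2, which sits five methylene groups away from the next functional group, in few steps.

The strategy rests on the unit C1'–C1–C2(O). Ring A, the benzylic carbon and a heteroatom-bearing stereocentre of the right absolute sense are the skeleton of L-phenylalanine, whose carboxyl carbon becomes C3. The amino acid lacks only the hydroxyls on C3' and C5'. Both are meta to the single ring substituent on C1', the two positions that a sterically governed C–H functionalisation of a monosubstituted benzene reaches.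

## Retrosynthetic reasoning

**From 25 to 24.** The two phenolic O–H bonds are traced back to O–benzyl bonds, which are cut last. The acetyl group must go onto the C2 oxygen while the phenols are masked, otherwise three hydroxyls compete. Benzyl ethers leave under neutral hydrogenolysis, which disturbs neither the acetate nor the C8 ketone.

**From 24 to 23 and 22.** The acetyl–oxygen bond at C2 is disconnected to the free alcohol 23. Alcohol 23 comes from 22, in which the C2 oxygen carries a silyl group and C8 a cyclic ketal. Once the chain is saturated neither mask is needed, so a single acid treatment should remove both.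

**From 22 to 21, and on to 10 and 19.** The chain is cut between C3 and C4, in the form of a double bond. C3 is the former carboxyl carbon of the amino acid, so an aldehyde at C3 (10) is available without extra carbon–carbon chemistry. The other half becomes the phosphonium salt 19, which holds C4–C13 with the ketone masked. A cut nearer the ketone would waste this built-in handle, and a cut at C1–C2 or C2–C3 would put the stereocentre at risk. The olefination need not control geometry, because alkene 21 is saturated at once. The saturation must spare two benzyl ethers and an allylic C–O bond, so it calls for metal-free hydrogen transfer rather than hydrogenation over a metal.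

**From 19 to 18, 17, 14 and 12, and to the starting materials 11 and 15.** Inside the side chain the C8–C9 bond is cut: a five-carbon acyl unit C4–C8 is joined to the pentyl nucleophile 16 made from 15. Lactone 11 holds exactly C4–C8 with its two ends at different oxidation levels. Opening it with bromide gives 12, and its acid end is converted, through 13, into the amide 14, which accepts only one equivalent of an organometallic. Ketone 17 is then masked as 18 and the bromide end quaternised to 19.

**From 10 to 9 and 7.** The aldehyde comes from partial reduction of methyl ester 9, and 9 from resorcinol 7 by double O-benzylation. These are protecting and redox adjustments that form no skeletal bond.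

**From 7 to 4 (the key disconnection).** Both aryl C–O bonds, C3'–O and C5'–O, are cut back to C–H bonds. Ring A of 4 has a single substituent, so its two meta positions are equivalent. Once one of them is occupied, the other is the only ring C–H not flanked by a substituent. The forward reaction must deliver two boron atoms from 5 to these positions by catalytic C–H activation (giving 6) and exchange both for oxygen in the same flask, without touching the α-silyloxy ester. What is gained is that no pre-oxygenated aromatic building block and no asymmetric step is needed. The price is that the para position C4' competes in the first borylation.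

**From 4 to 3, 2 and 1.** The silyl ether and the methyl ester are protecting operations. Acid 2 comes from L-phenylalanine 1 by exchange of the C2–N bond for a C2–O bond with overall retention. Compounds 2 to 10 and 21 are S and the saturated compounds 22 to 25 are R with the same spatial arrangement, because C3 drops in priority below C1 once it is no longer a carbonyl or alkene carbon.

## Alternatives that were turned down

**Alternative 1:** Ring A is built instead of bought. The bonds C1'–C6' and C4'–C5' are disconnected, leading to the enone A1, (3E,6R)-6-[(tert-butyldimethylsilyl)oxy]-11-(2-pentyl-1,3-dioxolan-2-yl)undec-3-en-2-one, which already holds the whole chain and C2, and to dimethyl malonate A2. In the forward direction an alkoxide base would add A2 to the β-carbon of A1. The methyl ketone enolate would then acylate one ester group and close the six-membered ring as the cyclohexane-1,3-dione A3, methyl 6-{(R)-2-[(tert-butyldimethylsilyl)oxy]-7-(2-pentyl-1,3-dioxolan-2-yl)heptyl}-2,4-dioxocyclohexane-1-carboxylate.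
- For it: both ring oxygens are placed by construction, so nothing is lost to a para isomer. On regiochemistry this route is stronger than the chosen one.
- Against it: A3 is still three operations from a resorcinol (ester hydrolysis, decarboxylation, oxidative aromatisation). The aromatisation of a dione carrying a silyl ether, a ketal and several enolisable positions is the weak link.
- Against it: A1 has acidic hydrogens on C1, γ to the carbonyl. The alkoxide can form the dienolate and expel the silyloxy group from C2 in a vinylogous elimination, which would destroy the only stereocentre.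
- Against it: C2 has to be created by a separate asymmetric step, because nothing in A1 comes from the chiral pool.
- Comparison: the chosen route gives up perfect regiocontrol. In return the ring is aromatic from the start, C2 is taken from the amino acid, and the oxygenated ring is reached in four steps.

**Alternative 2:** The chain is cut on both sides of the carbonyl carbon, at C7–C8 and C8–C9, and C8 is supplied by the one-carbon linchpin tosylmethyl isocyanide A4. Deprotonated A4 would be alkylated first by 1-iodopentane A5 and then by the iodide A6, {[(2R)-1-[3,5-bis(benzyloxy)phenyl]-7-iodoheptan-2-yl]oxy}(tert-butyl)dimethylsilane. The product is the dialkylated isocyanide A7, (2R)-1-[3,5-bis(benzyloxy)phenyl]-2-[(tert-butyldimethylsilyl)oxy]-8-isocyano-8-tosyltridecane (C8 as a mixture), from which mild acid would release the ketone.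
- For it: the plan is convergent, the ketone is born masked, and no alkene has to be reduced. For the assembly of the chain it is at least as good as the olefination and ketal sequence used here, and it saves a protection step.
- Against it: the second alkylation, of a hindered monoalkylated carbanion by an unactivated primary iodide, is the slow one. In one pot, two electrophiles compete over two stages, so symmetrical dialkylation products are to be expected unless the stages are separated.
- Against it: the disconnection does not address ring A or C2. A6 must already contain the protected resorcinol, the stereocentre and a five-carbon ω-iodo chain, which still needs an asymmetric entry and a chain extension from C3 to C7.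
- Comparison: the chosen strategy solves the two problems this one leaves open, the ring oxygens and C2, from one purchased amino acid. It pays for that with a conventional olefination for the chain.

**Alternative 3:** Ring A is assembled by a thermal benzannulation. The bonds C3'–C4', C5'–C6' and C2'–C3' are disconnected to the cyclobutenone A8, 3-[(2R)-2-[(tert-butyldimethylsilyl)oxy]-8-oxotridecyl]cyclobut-2-en-1-one, and ethoxyacetylene A9. On heating, A8 would open electrocyclically and add A9 across its two alkyne carbons. A second ring opening and a 6π closure with tautomerisation would then give the resorcinol monoethyl ether A10, 3-ethoxy-5-{(R)-2-[(tert-butyldimethylsilyl)oxy]-8-oxotridecyl}phenol.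
- For it: the reaction is neutral and metal-free, and the free C8 ketone is tolerated. The mechanism puts the oxygens on C3' and C5' and nowhere else. On regiocontrol it beats the chosen route.
- Against it: the aryl ethyl ether has to be cleaved at the end. That needs a strong Lewis acid or a hard nucleophile, and neither is compatible with the secondary acetate. The ether would have to go before acetylation and the phenols be reprotected. The differentiation of the two ring oxygens has no value for a symmetrical resorcinol.
- Against it: A8 is not commercial. It must be built on a chain that already contains C2, which again needs its own asymmetric step.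
- Comparison: more steps before and after the key step. The chosen route functionalises a ring that is already present and needs only benzyl ethers that leave under neutral conditions.

Key step: step 4

Remark on the chemistry: alkene 21 is drawn as the Z isomer expected from a non-stabilised ylide; any E isomer would be carried on, since step 13 removes the double bond. KHSO5 is used as its commercial triple salt 2KHSO5·KHSO4·K2SO4.

## Route

Step 1
Reactants: 1 L-phenylalanine
Product: 2 (2S)-2-hydroxy-3-phenylpropanoic acid
Conditions: NaNO2, 1 M H2SO4, H2O, 0 °C → rt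
Reagents that add atoms: water, O
Why: Diazotisation of the α-amino acid followed by substitution with neighbouring-group participation of the carboxylate; two successive inversions give net retention, so C2 keeps the L arrangement and is now oxygenated.

Step 2
Reactants: 2 (2S)-2-hydroxy-3-phenylpropanoic acid
Product: 3 methyl (2S)-2-hydroxy-3-phenylpropanoate
Conditions: MeOH, conc. H2SO4 (cat.), reflux
Reagents that add atoms: methanol, CO
Why: Fischer esterification; acid catalysis does not enolise an α-hydroxy acid, so C2 is untouched.

Step 3
Reactants: 3 methyl (2S)-2-hydroxy-3-phenylpropanoate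
Product: 4 methyl (2S)-2-[(tert-butyldimethylsilyl)oxy]-3-phenylpropanoate
Conditions: tBuMe2SiCl, imidazole, DMF, rt
Reagents that add atoms: tert-butyldimethylsilyl chloride, CC(C)(C)[Si](C)(C)Cl
Why: Imidazole-promoted silylation of a secondary alcohol; the bulky silyl ether suppresses enolisation at C2 and is meant to survive steps 4 to 13.

Step 4
Reactants: 4 methyl (2S)-2-[(tert-butyldimethylsilyl)oxy]-3-phenylpropanoate; 5 bis(pinacolato)diboron
Product: 7 methyl (2S)-2-[(tert-butyldimethylsilyl)oxy]-3-(3,5-dihydroxyphenyl)propanoate, via the 3,5-bis(pinacolboronate) 6 (not isolated)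
Conditions: [Ir(OMe)(cod)]2 (1.5 mol %), 4,4'-di-tert-butyl-2,2'-bipyridine (3 mol %), B2pin2 (2.0 equiv), THF, 80 °C; evaporate; KHSO5 (as 2KHSO5·KHSO4·K2SO4), acetone/H2O, 0 °C → rt, short contact; aq. NaHSO3
Reagents that add atoms: bis(pinacolato)diboron 5 (boryl groups of 6), CC1(C)OB(OC1(C)C)B1OC(C)(C)C(C)(C)O1; potassium peroxymonosulfate (both phenol oxygens), [K+].[O-]S(=O)(=O)OO
Why: The precatalyst, the bipyridine and 5 form a tris(boryl) complex of trivalent iridium with one free site; it cleaves an aromatic C–H bond, C–B reductive elimination releases the aryl boronate, and the pinacolborane formed serves as a second boron source. The closest known reaction type is the sterically controlled iridium-catalysed arene C–H borylation (Hartwig–Miyaura type) with oxidation to the phenol in the same flask, including 3,5-diborylation of monosubstituted benzenes. The selectivity needed is C3' and C5' over C2', C4' and C6'; C2' and C6' flank the branched side chain and are not attacked, and a ring borylated at C3' has only C5' left as a C–H without an ortho neighbour, so it should be driven on to 6 by the excess of 5. The first borylation can also fall on C4', and such material stops at the mono stage; this statistical share is an accepted loss and should be easy to remove after oxidation as a much less polar mono-phenol. In the oxidation peroxymonosulfate adds to boron, the aryl group shifts from boron to oxygen with loss of sulfate, and hydrolysis of the borate gives the phenol at the same carbon. No ring is closed and no stereocentre is formed. The borylation is neutral and the oxidation brief and only mildly acidic, so the α-silyloxy ester should neither enolise nor lose its silyl group, and sp3 C–H bonds (benzylic, Si–CH3, O–CH3) react far more slowly with this ligand.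

Step 5
Reactants: 7 methyl (2S)-2-[(tert-butyldimethylsilyl)oxy]-3-(3,5-dihydroxyphenyl)propanoate; 8 benzyl bromide
Product: 9 methyl (2S)-3-[3,5-bis(benzyloxy)phenyl]-2-[(tert-butyldimethylsilyl)oxy]propanoate
Conditions: BnBr (2.4 equiv), K2CO3, DMF, rt
Reagents that add atoms: benzyl bromide 8, BrCc1ccccc1
Why: Williamson etherification of both phenols; carbonate is too weak a base to enolise the α-silyloxy ester, and benzyl ethers can be removed at the end under neutral conditions.

Step 6
Reactants: 9 methyl (2S)-3-[3,5-bis(benzyloxy)phenyl]-2-[(tert-butyldimethylsilyl)oxy]propanoate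
Product: 10 (2S)-3-[3,5-bis(benzyloxy)phenyl]-2-[(tert-butyldimethylsilyl)oxy]propanal
Conditions: iBu2AlH (1.1 equiv), CH2Cl2, −78 °C; MeOH, then aq. potassium sodium tartrate
Reagents that add atoms: none
Why: Partial reduction of an ester with one hydride equivalent; the tetrahedral aluminium hemiacetal, stabilised by the neighbouring silyloxy oxygen, persists at −78 °C, so the aldehyde is set free only after the hydride is quenched. The aldehyde is used at once to protect C2.

Step 7
Reactants: 11 δ-valerolactone
Product: 12 5-bromopentanoic acid
Conditions: 48% aq. HBr, conc. H2SO4, rt → 60 °C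
Reagents that add atoms: hydrogen bromide, Br
Why: Acid-mediated lactone opening; bromide substitutes at the primary O-alkyl carbon (SN2) of the protonated lactone and so differentiates the two ends of the C4–C8 unit.

Step 8
Reactants: 12 5-bromopentanoic acid
Product: 14 5-bromo-N-methoxy-N-methylpentanamide, via 5-bromopentanoyl chloride 13 (not isolated)
Conditions: (COCl)2, DMF (cat.), CH2Cl2, 0 °C → rt; evaporate; MeNH(OMe)·HCl, pyridine, CH2Cl2, 0 °C → rt
Reagents that add atoms: oxalyl chloride (chlorine of 13), ClC(=O)C(Cl)=O; N,O-dimethylhydroxylamine hydrochloride, Cl.CNOC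
Why: Acid chloride formation and amide coupling; the Weinreb amide is chosen so that the next step stops cleanly at the ketone.

Step 9
Reactants: 14 5-bromo-N-methoxy-N-methylpentanamide; 15 1-bromopentane
Product: 17 1-bromodecan-5-one, via pentylmagnesium bromide 16 (not isolated)
Conditions: 15, Mg, THF, rt → reflux; then 14, THF, 0 °C; 1 M HCl
Reagents that add atoms: 1-bromopentane 15 (pentyl group), CCCCCBr; magnesium (in 16 only), [Mg]
Why: Weinreb ketone synthesis forms C8–C9; the chelated tetrahedral adduct collapses to the ketone only on acidic quench, and an unactivated primary C–Br bond does not couple with an alkyl Grignard reagent at 0 °C without a catalyst.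

Step 10
Reactants: 17 1-bromodecan-5-one
Product: 18 2-(4-bromobutyl)-2-pentyl-1,3-dioxolane
Conditions: HOCH2CH2OH, p-TsOH·H2O (cat.), toluene, reflux, Dean–Stark
Reagents that add atoms: ethylene glycol, OCCO
Why: Acid-catalysed ketalisation with azeotropic removal of water; the dioxolane masks C8 against the ylide of step 12 and the hydrazide of step 13.

Step 11
Reactants: 18 2-(4-bromobutyl)-2-pentyl-1,3-dioxolane
Product: 19 triphenyl[4-(2-pentyl-1,3-dioxolan-2-yl)butyl]phosphonium bromide
Conditions: PPh3, MeCN, reflux
Reagents that add atoms: triphenylphosphine, c1ccc(cc1)P(c1ccccc1)c1ccccc1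
Why: SN2 quaternisation of the phosphine by a primary bromide; the neutral conditions leave the ketal intact.

Step 12
Reactants: 19 triphenyl[4-(2-pentyl-1,3-dioxolan-2-yl)butyl]phosphonium bromide; 10 (2S)-3-[3,5-bis(benzyloxy)phenyl]-2-[(tert-butyldimethylsilyl)oxy]propanal
Product: 21 tert-butyl({(2S,3Z)-1-[3,5-bis(benzyloxy)phenyl]-7-(2-pentyl-1,3-dioxolan-2-yl)hept-3-en-2-yl}oxy)dimethylsilane, via the phosphorus ylide 20 (not isolated)
Conditions: 19 (1.3 equiv), NaN(SiMe3)2 (1.2 equiv), THF, −78 → 0 °C; then 10, −78 °C → rt
Reagents that add atoms: none
Why: Wittig olefination with a non-stabilised ylide forms C3=C4; Z selectivity is expected but does not matter. A slight deficit of base relative to the salt and addition of the aldehyde at −78 °C keep enolisation of the α-silyloxy aldehyde low, so C2 should pass unchanged.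

Step 13
Reactants: 21 tert-butyl({(2S,3Z)-1-[3,5-bis(benzyloxy)phenyl]-7-(2-pentyl-1,3-dioxolan-2-yl)hept-3-en-2-yl}oxy)dimethylsilane
Product: 22 tert-butyl({(2R)-1-[3,5-bis(benzyloxy)phenyl]-7-(2-pentyl-1,3-dioxolan-2-yl)heptan-2-yl}oxy)dimethylsilane
Conditions: p-TolSO2NHNH2 (excess, in portions), NaOAc, DME/H2O, reflux
Reagents that add atoms: none
Why: Diimide reduction; diimide formed in the flask transfers two hydrogens to the alkene in a concerted syn fashion. No metal is present, so neither the benzyl ethers nor the allylic C2–O bond is cleaved, and the ketal prevents hydrazone formation at C8.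

Step 14
Reactants: 22 tert-butyl({(2R)-1-[3,5-bis(benzyloxy)phenyl]-7-(2-pentyl-1,3-dioxolan-2-yl)heptan-2-yl}oxy)dimethylsilane
Product: 23 (12R)-13-[3,5-bis(benzyloxy)phenyl]-12-hydroxytridecan-6-one
Conditions: 3 M aq. HCl/THF/MeOH (1:2:1), rt
Reagents that add atoms: water, O
Why: Acid-catalysed cleavage of the silyl ether (at silicon, so the C2–O bond is not broken) and hydrolysis of the ketal in one operation; aryl benzyl ethers are stable to dilute mineral acid.

Step 15
Reactants: 23 (12R)-13-[3,5-bis(benzyloxy)phenyl]-12-hydroxytridecan-6-one
Product: 24 (2R)-1-[3,5-bis(benzyloxy)phenyl]-8-oxotridecan-2-yl acetate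
Conditions: Ac2O, pyridine, DMAP (cat.), CH2Cl2, 0 °C → rt
Reagents that add atoms: acetic anhydride, CC(=O)OC(C)=O
Why: Acylation under nucleophilic catalysis; with both phenols still benzylated, the C2 hydroxyl is the only one available.

Step 16
Reactants: 24 (2R)-1-[3,5-bis(benzyloxy)phenyl]-8-oxotridecan-2-yl acetate
Product: 25 (2R)-1-(3,5-dihydroxyphenyl)-8-oxotridecan-2-yl acetate
Conditions: H2 (1 atm), Pd/C (10%), EtOAc, rt
Reagents that add atoms: none
Why: Hydrogenolysis of the two benzylic C–O bonds over palladium; the dialkyl ketone and the homobenzylic (not benzylic) secondary acetate are inert under these conditions.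

## Compound list

1 | L-phenylalanine | N[C@@H](Cc1ccccc1)C(=O)O | starting material
2 | (2S)-2-hydroxy-3-phenylpropanoic acid | O[C@@H](Cc1ccccc1)C(=O)O | intermediate
3 | methyl (2S)-2-hydroxy-3-phenylpropanoate | COC(=O)[C@H](Cc1ccccc1)O | intermediate
4 | methyl (2S)-2-[(tert-butyldimethylsilyl)oxy]-3-phenylpropanoate | COC(=O)[C@H](Cc1ccccc1)O[Si](C)(C)C(C)(C)C | intermediate
5 | bis(pinacolato)diboron | CC1(C)OB(OC1(C)C)B1OC(C)(C)C(C)(C)O1 | starting material
6 | methyl (2S)-3-[3,5-bis(4,4,5,5-tetramethyl-1,3,2-dioxaborolan-2-yl)phenyl]-2-[(tert-butyldimethylsilyl)oxy]propanoate | COC(=O)[C@H](Cc1cc(B2OC(C)(C)C(C)(C)O2)cc(B2OC(C)(C)C(C)(C)O2)c1)O[Si](C)(C)C(C)(C)C | intermediate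
7 | methyl (2S)-2-[(tert-butyldimethylsilyl)oxy]-3-(3,5-dihydroxyphenyl)propanoate | COC(=O)[C@H](Cc1cc(O)cc(O)c1)O[Si](C)(C)C(C)(C)C | intermediate
8 | benzyl bromide | BrCc1ccccc1 | starting material
9 | methyl (2S)-3-[3,5-bis(benzyloxy)phenyl]-2-[(tert-butyldimethylsilyl)oxy]propanoate | COC(=O)[C@H](Cc1cc(OCc2ccccc2)cc(OCc2ccccc2)c1)O[Si](C)(C)C(C)(C)C | intermediate
10 | (2S)-3-[3,5-bis(benzyloxy)phenyl]-2-[(tert-butyldimethylsilyl)oxy]propanal | O=C[C@H](Cc1cc(OCc2ccccc2)cc(OCc2ccccc2)c1)O[Si](C)(C)C(C)(C)C | intermediate
11 | δ-valerolactone | O=C1CCCCO1 | starting material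
12 | 5-bromopentanoic acid | OC(=O)CCCCBr | intermediate
13 | 5-bromopentanoyl chloride | ClC(=O)CCCCBr | intermediate
14 | 5-bromo-N-methoxy-N-methylpentanamide | CON(C)C(=O)CCCCBr | intermediate
15 | 1-bromopentane | CCCCCBr | starting material
16 | pentylmagnesium bromide | CCCCC[Mg]Br | intermediate
17 | 1-bromodecan-5-one | CCCCCC(=O)CCCCBr | intermediate
18 | 2-(4-bromobutyl)-2-pentyl-1,3-dioxolane | CCCCCC1(CCCCBr)OCCO1 | intermediate
19 | triphenyl[4-(2-pentyl-1,3-dioxolan-2-yl)butyl]phosphonium bromide | CCCCCC1(CCCC[P+](c2ccccc2)(c2ccccc2)c2ccccc2)OCCO1.[Br-] | intermediate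
20 | triphenyl[4-(2-pentyl-1,3-dioxolan-2-yl)butylidene]phosphorane | CCCCCC1(CCCC=P(c2ccccc2)(c2ccccc2)c2ccccc2)OCCO1 | intermediate
21 | tert-butyl({(2S,3Z)-1-[3,5-bis(benzyloxy)phenyl]-7-(2-pentyl-1,3-dioxolan-2-yl)hept-3-en-2-yl}oxy)dimethylsilane | CCCCCC1(CCC/C=C\[C@H](Cc2cc(OCc3ccccc3)cc(OCc3ccccc3)c2)O[Si](C)(C)C(C)(C)C)OCCO1 | intermediate
22 | tert-butyl({(2R)-1-[3,5-bis(benzyloxy)phenyl]-7-(2-pentyl-1,3-dioxolan-2-yl)heptan-2-yl}oxy)dimethylsilane | CCCCCC1(CCCCC[C@H](Cc2cc(OCc3ccccc3)cc(OCc3ccccc3)c2)O[Si](C)(C)C(C)(C)C)OCCO1 | intermediate
23 | (12R)-13-[3,5-bis(benzyloxy)phenyl]-12-hydroxytridecan-6-one | CCCCCC(=O)CCCCC[C@H](Cc1cc(OCc2ccccc2)cc(OCc2ccccc2)c1)O | intermediate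
24 | (2R)-1-[3,5-bis(benzyloxy)phenyl]-8-oxotridecan-2-yl acetate | CCCCCC(=O)CCCCC[C@H](Cc1cc(OCc2ccccc2)cc(OCc2ccccc2)c1)OC(C)=O | intermediate
25 | (2R)-1-(3,5-dihydroxyphenyl)-8-oxotridecan-2-yl acetate | CCCCCC(=O)CCCCC[C@H](Cc1cc(O)cc(O)c1)OC(C)=O | target

## Step count and least certain steps

Total step count: 16. Longest linear sequence: 11 steps (steps 1 to 6 and 12 to 16, from 1 to 25); the side chain branch (steps 7 to 11) joins at step 12.

**Step 4 (key step).** The first borylation is not selective between the meta and para positions, and material borylated at C4' stops there. This drains substrate, and the second borylation may stall before all meta-monoborylated material is converted. In the oxidation stage the electron-rich resorcinol may be oxidised further, or the silyl ether may suffer acid-induced loss if contact is prolonged.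

Fallback: the C–H oxygenation is given up and ring A is bought with its oxygens. No compound before 7 carries ring oxygen, so the fallback sets out from benzyl bromide 8. With K2CO3 in DMF it would O-benzylate commercial 5-bromobenzene-1,3-diol to 1-bromo-3,5-bis(benzyloxy)benzene F1. Mg in THF converts this to [3,5-bis(benzyloxy)phenyl]magnesium bromide F2. With catalytic CuI at −30 °C, F2 opens commercial methyl (2S)-oxirane-2-carboxylate (COC(=O)[C@@H]1CO1) at its CH2 carbon, leaving the stereocentre untouched, to give methyl (2S)-3-[3,5-bis(benzyloxy)phenyl]-2-hydroxypropanoate F3. Silylation under the conditions of step 3 comes back to the route at 9.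

**Step 6.** Over-reduction to the primary alcohol can occur if the tetrahedral adduct collapses before the quench. The aldehyde may also lose configurational purity at C2 on prolonged handling.

Fallback: it sets out from 9. MeNH(OMe)·HCl and iPrMgCl in THF at −20 °C convert the ester into the Weinreb amide (2S)-3-[3,5-bis(benzyloxy)phenyl]-2-[(tert-butyldimethylsilyl)oxy]-N-methoxy-N-methylpropanamide F4. Its chelated adduct with LiAlH4 (THF, −78 °C) cannot take up a second hydride and releases the aldehyde only on quench. The fallback comes back at 10.

**Step 12.** The ylide is a strong base. Enolisation of the α-silyloxy aldehyde would erode the configuration at C2, and the branched aldehyde may be olefinated slowly enough for this to compete.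

Fallback: the C3–C4 bond is made as a single bond by substitution, without an aldehyde. It sets out from 9 and uses bromide 18. iBu2AlH (2.5 equiv, CH2Cl2, −78 → 0 °C) reduces the ester to (2S)-3-[3,5-bis(benzyloxy)phenyl]-2-[(tert-butyldimethylsilyl)oxy]propan-1-ol F5. Tf2O and 2,6-lutidine (CH2Cl2, −78 °C) give (2S)-3-[3,5-bis(benzyloxy)phenyl]-2-[(tert-butyldimethylsilyl)oxy]propyl trifluoromethanesulfonate F6, used at once. The Grignard reagent [4-(2-pentyl-1,3-dioxolan-2-yl)butyl]magnesium bromide F7, made from 18 and Mg in THF, displaces the triflate under CuBr·SMe2 catalysis (THF/Et2O, −78 → 0 °C). The fallback comes back at 22 and also bypasses step 13.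

**Step 13.** Diimide disproportionates quickly, and a Z-disubstituted alkene with a bulky allylic silyloxy group takes up hydrogen slowly. Incomplete reduction, despite repeated charges of reagent, is the likely failure.

Fallback: the alkene is hydrogenated over a metal and the loss of the benzyl groups is accepted. It sets out from 21. H2 over Pd/C in EtOAc saturates the alkene while the C2 oxygen is still silylated (no allylic acetate is present) and removes both benzyl groups, giving 5-[(2R)-2-[(tert-butyldimethylsilyl)oxy]-7-(2-pentyl-1,3-dioxolan-2-yl)heptyl]benzene-1,3-diol F8. Aqueous HCl in THF/MeOH gives (12R)-13-(3,5-dihydroxyphenyl)-12-hydroxytridecan-6-one F9. Ac2O and pyridine acetylate all three hydroxyls to 5-[(2R)-2-(acetyloxy)-8-oxotridecyl]-1,3-phenylene diacetate F10. Pyrrolidine (2.2 equiv, MeCN, 0 °C) then cleaves only the two much more reactive aryl acetates by aminolysis. The fallback comes back at the target 25.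

## Further compounds

F1 | step 4 | 1-bromo-3,5-bis(benzyloxy)benzene | Brc1cc(OCc2ccccc2)cc(OCc2ccccc2)c1
F2 | step 4 | [3,5-bis(benzyloxy)phenyl]magnesium bromide | Br[Mg]c1cc(OCc2ccccc2)cc(OCc2ccccc2)c1
F3 | step 4 | methyl (2S)-3-[3,5-bis(benzyloxy)phenyl]-2-hydroxypropanoate | COC(=O)[C@H](Cc1cc(OCc2ccccc2)cc(OCc2ccccc2)c1)O
F4 | step 6 | (2S)-3-[3,5-bis(benzyloxy)phenyl]-2-[(tert-butyldimethylsilyl)oxy]-N-methoxy-N-methylpropanamide | CON(C)C(=O)[C@H](Cc1cc(OCc2ccccc2)cc(OCc2ccccc2)c1)O[Si](C)(C)C(C)(C)C
F5 | step 12 | (2S)-3-[3,5-bis(benzyloxy)phenyl]-2-[(tert-butyldimethylsilyl)oxy]propan-1-ol | OC[C@H](Cc1cc(OCc2ccccc2)cc(OCc2ccccc2)c1)O[Si](C)(C)C(C)(C)C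
F6 | step 12 | (2S)-3-[3,5-bis(benzyloxy)phenyl]-2-[(tert-butyldimethylsilyl)oxy]propyl trifluoromethanesulfonate | FC(F)(F)S(=O)(=O)OC[C@H](Cc1cc(OCc2ccccc2)cc(OCc2ccccc2)c1)O[Si](C)(C)C(C)(C)C
F7 | step 12 | [4-(2-pentyl-1,3-dioxolan-2-yl)butyl]magnesium bromide | CCCCCC1(CCCC[Mg]Br)OCCO1
F8 | step 13 | 5-[(2R)-2-[(tert-butyldimethylsilyl)oxy]-7-(2-pentyl-1,3-dioxolan-2-yl)heptyl]benzene-1,3-diol | CCCCCC1(CCCCC[C@H](Cc2cc(O)cc(O)c2)O[Si](C)(C)C(C)(C)C)OCCO1
F9 | step 13 | (12R)-13-(3,5-dihydroxyphenyl)-12-hydroxytridecan-6-one | CCCCCC(=O)CCCCC[C@H](Cc1cc(O)cc(O)c1)O
F10 | step 13 | 5-[(2R)-2-(acetyloxy)-8-oxotridecyl]-1,3-phenylene diacetate | CCCCCC(=O)CCCCC[C@H](Cc1cc(OC(C)=O)cc(OC(C)=O)c1)OC(C)=O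
A1 | alternative 1 | (3E,6R)-6-[(tert-butyldimethylsilyl)oxy]-11-(2-pentyl-1,3-dioxolan-2-yl)undec-3-en-2-one | CC(=O)/C=C/C[C@@H](CCCCCC1(CCCCC)OCCO1)O[Si](C)(C)C(C)(C)C
A2 | alternative 1 | dimethyl malonate | COC(=O)CC(=O)OC
A3 | alternative 1 | methyl 6-{(R)-2-[(tert-butyldimethylsilyl)oxy]-7-(2-pentyl-1,3-dioxolan-2-yl)heptyl}-2,4-dioxocyclohexane-1-carboxylate (ring centres as a mixture) | COC(=O)C1C(=O)CC(=O)CC1C[C@@H](CCCCCC2(CCCCC)OCCO2)O[Si](C)(C)C(C)(C)C
A4 | alternative 2 | tosylmethyl isocyanide | Cc1ccc(cc1)S(=O)(=O)C[N+]#[C-]
A5 | alternative 2 | 1-iodopentane | CCCCCI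
A6 | alternative 2 | {[(2R)-1-[3,5-bis(benzyloxy)phenyl]-7-iodoheptan-2-yl]oxy}(tert-butyl)dimethylsilane | ICCCCC[C@H](Cc1cc(OCc2ccccc2)cc(OCc2ccccc2)c1)O[Si](C)(C)C(C)(C)C
A7 | alternative 2 | (2R)-1-[3,5-bis(benzyloxy)phenyl]-2-[(tert-butyldimethylsilyl)oxy]-8-isocyano-8-tosyltridecane (C8 as a mixture) | CCCCCC([N+]#[C-])(S(=O)(=O)c1ccc(C)cc1)CCCCC[C@H](Cc1cc(OCc2ccccc2)cc(OCc2ccccc2)c1)O[Si](C)(C)C(C)(C)C
A8 | alternative 3 | 3-[(2R)-2-[(tert-butyldimethylsilyl)oxy]-8-oxotridecyl]cyclobut-2-en-1-one | O=C1C=C(C[C@@H](CCCCCC(=O)CCCCC)O[Si](C)(C)C(C)(C)C)C1
A9 | alternative 3 | ethoxyacetylene | CCOC#C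
A10 | alternative 3 | 3-ethoxy-5-{(R)-2-[(tert-butyldimethylsilyl)oxy]-8-oxotridecyl}phenol | CCOc1cc(O)cc(C[C@@H](CCCCCC(=O)CCCCC)O[Si](C)(C)C(C)(C)C)c1
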